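**Plan**
1. Numbering: C1 is the ester carbon, C2 its α-carbon, C3–C6 the four dioxane carbons, and C7–C8 the linker to the cyclohexenone. In this numbering the target is (2R,3S,6R).
2. Enabling feature: the two oxygens of the 1,2-dioxane ring sit on C3 and C6, 1,4-related across the C4–C5 bridge. The C2 branch on C3 is cis to the methyl on C6, which is the pattern left when one O2 molecule adds to one face of a C3=C4–C5=C6 diene.
3. Cuts, in order: C1 ester back to a silyl-protected CH2OH; C4–C5 back to C4=C5; C3–O and C6–O together (diene + O2); C3=C4 (sulfone + enal); then C6–CH3, C4–C5 and the ring C=O (ynoate, alkyne, β-ionone).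
4. Forward: the carbocycle comes ready-made with β-ionone and is oxidised to the enone before any singlet oxygen is used. The chain is extended at C4 and methylated at C6, then joined to the C1–C3 piece at C3=C4. The dioxane ring is closed last.
5. Stereochemistry: C2 comes from methyl (S)-3-hydroxy-2-methylpropanoate. The C3/C6 relative configuration comes from the (3E,5Z) diene geometry (Julia–Kocienski for E, syn-carbocupration for Z). Their absolute sense comes from the C2-controlled choice of diene face.

Key step: step 13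

Remark: the spatial arrangement at C2 is never altered. Its descriptor changes only through CIP priorities: S in 12, 13, 15–18 and 21–23; R in 14, 19 and 24–26.

**Step 1**
Reactants: 1 β-ionone [(3E)-4-(2,6,6-trimethylcyclohex-1-en-1-yl)but-3-en-2-one]
Product: 2 dihydro-β-ionone [4-(2,6,6-trimethylcyclohex-1-en-1-yl)butan-2-one]
Conditions: H2 (1 atm), Pd/C, EtOAc, rt, stopped after one equivalent of H2
Reagents that add atoms: none
Why: Heterogeneous catalytic hydrogenation saturates the unhindered disubstituted enone C=C far faster than the tetrasubstituted ring alkene next to the gem-dimethyl carbon, so uptake should stop at the dihydro ketone.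

**Step 2**
Reactants: 2 dihydro-β-ionone
Product: 4 2-(but-3-yn-1-yl)-1,3,3-trimethylcyclohex-1-ene, via enol phosphate 3 (not isolated)
Conditions: LiN(iPr)2, THF, −78 °C; ClP(O)(OEt)2, −78 °C → rt; LiN(iPr)2 (2.3 equiv), −78 °C → rt; H2O
Reagents that add atoms: none
Why: Kinetic deprotonation takes a methyl proton, O-phosphorylation fixes the terminal enolate as 3, and excess amide base expels diethyl phosphate by β-elimination (the standard methyl ketone to terminal alkyne conversion), conditions to which the ring alkene is indifferent.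

**Step 3**
Reactants: 4 2-(but-3-yn-1-yl)-1,3,3-trimethylcyclohex-1-ene
Product: 6 methyl 5-(2,6,6-trimethylcyclohex-1-en-1-yl)pent-2-ynoate, via lithium acetylide 5 (not isolated)
Conditions: n-BuLi, THF, −78 °C; ClCO2Me, −78 → 0 °C
Reagents that add atoms: methyl chloroformate, COC(=O)Cl
Why: Acetylide formation followed by C-acylation with a chloroformate is the routine entry to 2-ynoates and brings in C4 as the ester carbon.

**Step 4**
Reactants: 6 methyl 5-(2,6,6-trimethylcyclohex-1-en-1-yl)pent-2-ynoate
Product: 8 methyl (2Z)-3-methyl-5-(2,6,6-trimethylcyclohex-1-en-1-yl)pent-2-enoate, via alkenylcuprate 7 (not isolated)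
Conditions: Me2CuLi (from CuI and MeLi), THF, −78 °C; sat. aq. NH4Cl added at −78 °C
Reagents that add atoms: lithium dimethylcuprate, [Li+].C[Cu-]C
Why: Conjugate syn-carbocupration by the Gilman reagent places the new methyl group and copper on the same side of C5=C6, and protonation of 7 at −78 °C, before it can equilibrate through the allenolate, occurs with retention, so the C7 chain ends cis to the ester, i.e. (Z).

**Step 5**
Reactants: 8 methyl (2Z)-3-methyl-5-(2,6,6-trimethylcyclohex-1-en-1-yl)pent-2-enoate
Product: 9 methyl (2Z)-3-methyl-5-(2,6,6-trimethyl-3-oxocyclohex-1-en-1-yl)pent-2-enoate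
Conditions: CrO3, 3,5-dimethylpyrazole, CH2Cl2, −20 °C
Reagents that add atoms: chromium trioxide, O=[Cr](=O)=O
Why: Allylic C–H oxidation by the hexavalent chromium–pyrazole complex engages the electron-rich tetrasubstituted alkene and, as in the oxidation of labd-8-enes and drim-8-enes to their 8-en-7-ones, should take the ring CH2 next to the methyl-bearing alkene carbon rather than the shielded side-chain CH2, while the allylic positions of the electron-poor enoate are spared.

**Step 6**
Reactants: 9 methyl (2Z)-3-methyl-5-(2,6,6-trimethyl-3-oxocyclohex-1-en-1-yl)pent-2-enoate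
Product: 10 3-[(3Z)-5-hydroxy-3-methylpent-3-en-1-yl]-2,4,4-trimethylcyclohex-2-en-1-ol (racemic at the ring carbinol)
Conditions: iBu2AlH (4 equiv), CH2Cl2, −78 → 0 °C; aq. potassium sodium tartrate
Reagents that add atoms: none
Why: iBu2AlH reduces the enoate to the allylic alcohol and the enone by 1,2-addition without touching either C=C or the (Z) geometry, and the uncontrolled ring carbinol centre is harmless because step 7 removes it.

**Step 7**
Reactants: 10 3-[(3Z)-5-hydroxy-3-methylpent-3-en-1-yl]-2,4,4-trimethylcyclohex-2-en-1-ol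
Product: 11 (2Z)-3-methyl-5-(2,6,6-trimethyl-3-oxocyclohex-1-en-1-yl)pent-2-enal
Conditions: MnO2 (activated, excess), CH2Cl2, rt
Reagents that add atoms: none
Why: MnO2 oxidises both allylic alcohols under neutral heterogeneous conditions, the established way from (Z)-allylic alcohols of the nerol type to (Z)-enals without E/Z leakage.

**Step 8**
Reactants: 12 methyl (2S)-3-hydroxy-2-methylpropanoate
Product: 13 methyl (2S)-2-methyl-3-(triisopropylsilyloxy)propanoate
Conditions: iPr3SiCl, imidazole, DMF, rt
Reagents that add atoms: triisopropylsilyl chloride, CC(C)[Si](Cl)(C(C)C)C(C)C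
Why: Routine silylation of a primary alcohol, in which imidazole is too weak a base to enolise the ester, so C2 keeps its configuration.

**Step 9**
Reactants: 13 methyl (2S)-2-methyl-3-(triisopropylsilyloxy)propanoate
Product: 14 (2R)-2-methyl-3-(triisopropylsilyloxy)propan-1-ol
Conditions: iBu2AlH (2.5 equiv), CH2Cl2, −78 → 0 °C; aq. potassium sodium tartrate
Reagents that add atoms: none
Why: Hydride reduction of the ester to the primary alcohol leaves the silyl ether and the stereocentre untouched.

**Step 10**
Reactants: 14 (2R)-2-methyl-3-(triisopropylsilyloxy)propan-1-ol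
Product: 15 5-{[(2S)-2-methyl-3-(triisopropylsilyloxy)propyl]sulfanyl}-1-phenyl-1H-tetrazole
Conditions: 1-phenyl-1H-tetrazole-5-thiol, PPh3, DIAD, THF, 0 °C → rt
Reagents that add atoms: 1-phenyl-1H-tetrazole-5-thiol, Sc1nnnn1-c1ccccc1
Why: Mitsunobu thioetherification displaces the activated primary hydroxyl at C3 with the acidic thiol and does not involve the neighbouring stereocentre.

**Step 11**
Reactants: 15 5-{[(2S)-2-methyl-3-(triisopropylsilyloxy)propyl]sulfanyl}-1-phenyl-1H-tetrazole
Product: 17 5-{[(2S)-2-methyl-3-(triisopropylsilyloxy)propyl]sulfonyl}-1-phenyl-1H-tetrazole, via sulfoxide 16 (not isolated)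
Conditions: (NH4)6Mo7O24·4H2O (cat.), 30% aq. H2O2, EtOH, 0 °C → rt
Reagents that add atoms: hydrogen peroxide, OO
Why: Molybdate-catalysed peroxide oxidation carries tetrazolyl sulfides through the sulfoxide to the sulfone and is tolerated by hindered silyl ethers.

**Step 12**
Reactants: 17 5-{[(2S)-2-methyl-3-(triisopropylsilyloxy)propyl]sulfonyl}-1-phenyl-1H-tetrazole; 11 (2Z)-3-methyl-5-(2,6,6-trimethyl-3-oxocyclohex-1-en-1-yl)pent-2-enal
Product: 19 (2R,3E,5Z)-diene 3-[(3Z,5E,7R)-3,7-dimethyl-8-(triisopropylsilyloxy)octa-3,5-dien-1-yl]-2,4,4-trimethylcyclohex-2-en-1-one, via potassiated sulfone 18 (not isolated)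
Conditions: KN(SiMe3)2, DME, −55 °C; then 11, −55 °C → rt
Reagents that add atoms: none
Why: In this Julia–Kocienski olefination the pre-formed sulfonyl carbanion adds to the aldehyde much faster than to the conjugated ring ketone, and Smiles rearrangement with anti-periplanar loss of SO2 and tetrazolate from the kinetically favoured anti adduct should give (E)-C3=C4 while C5=C6 stays (Z) and C2 is not deprotonated.

**Step 13**
Reactants: 19 (2R,3E,5Z)-diene; 20 dioxygen
Product: 21 (2S,3S,6R)-3,6-dihydro-1,2-dioxine 3-(2-{(3R,6S)-3-methyl-6-[(2S)-1-(triisopropylsilyloxy)propan-2-yl]-3,6-dihydro-1,2-dioxin-3-yl}ethyl)-2,4,4-trimethylcyclohex-2-en-1-one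
Conditions: O2 (bubbled), tetraphenylporphyrin (cat.), CH2Cl2, 0 °C, visible light (white LED)
Reagents that add atoms: none
Why: Energy transfer from the excited porphyrin turns ground-state O2 into singlet oxygen, which acts as the 2π partner in a concerted hetero-Diels–Alder reaction with the s-cis conformer of the C3–C6 diene, a reaction type long established for acyclic 1,3-dienes, including those with a fully substituted terminus. The six-membered peroxide ring closes in this single [4+2] event, the C3–O and C6–O bonds both forming on the same diene face from one O2 molecule. The C3/C6 relative configuration follows from the diene geometry, since the two outward-pointing groups (the C2 branch on the 3E alkene and the methyl on the 5Z alkene) finish cis and the inward-pointing C7 chain finishes trans to the C2 branch. The absolute sense of both new centres depends on the face attacked, which C2 governs: with its hydrogen lying in the diene plane along C3=C4, the CH2OSi(iPr)3 arm covers one face and oxygen should enter past the methyl group to give (3S,6R), a bias expected to be moderate, so the other facial isomer is removed by chromatography. Chemoselectivity rests on electronics, because the ring alkene belongs to an s-trans, tetrasubstituted enone that is too electron-poor to react, and the isolated reactivity of C3=C4 is low. The competing ene reaction at C5=C6 and stepwise, geometry-eroding additions are held down by an apolar aprotic solvent and by working at 0 °C rather than colder, so that the s-cis population is not frozen out.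

**Step 14**
Reactants: 21 (2S,3S,6R)-3,6-dihydro-1,2-dioxine
Product: 22 (2S,3S,6R)-1,2-dioxane 3-(2-{(3R,6S)-3-methyl-6-[(2S)-1-(triisopropylsilyloxy)propan-2-yl]-1,2-dioxan-3-yl}ethyl)-2,4,4-trimethylcyclohex-2-en-1-one
Conditions: KO2CN=NCO2K, AcOH, CH2Cl2–MeOH, 0 °C → rt (added in portions)
Reagents that add atoms: none
Why: Diimide transfers H2 in a concerted syn fashion to the unpolarised cis-disubstituted C4=C5 bond, does not cleave O–O bonds and ignores the tetrasubstituted enone alkene, which makes it the standard reagent for turning dihydrodioxines into dioxanes without touching a stereocentre.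

**Step 15**
Reactants: 22 (2S,3S,6R)-1,2-dioxane silyl ether
Product: 23 3-(2-{(3R,6S)-6-[(2S)-1-hydroxypropan-2-yl]-3-methyl-1,2-dioxan-3-yl}ethyl)-2,4,4-trimethylcyclohex-2-en-1-one
Conditions: HF·pyridine, pyridine, THF, 0 °C → rt
Reagents that add atoms: none
Why: Acidic fluoride cleaves the Si–O bond, and avoiding basic fluoride protects the C3–H next to the peroxide from base-induced fragmentation of the Kornblum–DeLaMare type.

**Step 16**
Reactants: 23 primary alcohol
Product: 25 (2R)-2-{(3S,6R)-6-methyl-6-[2-(2,6,6-trimethyl-3-oxocyclohex-1-en-1-yl)ethyl]-1,2-dioxan-3-yl}propanoic acid, via aldehyde 24 (not isolated)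
Conditions: TEMPO (cat.), PhI(OAc)2 (2.5 equiv), MeCN–H2O, rt
Reagents that add atoms: water, O
Why: Oxoammonium-mediated oxidation takes the primary alcohol through aldehyde 24 and its hydrate to the acid in a mildly acidic medium, in which dialkyl peroxides persist and neither epimerisation at C2 nor β-elimination of the peroxide is promoted.

**Step 17**
Reactants: 25 carboxylic acid
Product: 26 methyl diacarnoate A, methyl (2R)-2-{(3S,6R)-6-methyl-6-[2-(2,6,6-trimethyl-3-oxocyclohex-1-en-1-yl)ethyl]-1,2-dioxan-3-yl}propanoate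
Conditions: Me3SiCHN2, toluene–MeOH, 0 °C
Reagents that add atoms: (trimethylsilyl)diazomethane, C[Si](C)(C)C=[N+]=[N-]
Why: O-methylation of the acid by diazomethane released in situ proceeds under neutral conditions, so the base-labile β-peroxy ester and C2 are not put at risk.

**Compound list**
1 | β-ionone | CC(=O)/C=C/C1=C(C)CCCC1(C)C | starting material
2 | dihydro-β-ionone | CC(=O)CCC1=C(C)CCCC1(C)C | intermediate
3 | diethyl 4-(2,6,6-trimethylcyclohex-1-en-1-yl)but-1-en-2-yl phosphate | C=C(CCC1=C(C)CCCC1(C)C)OP(=O)(OCC)OCC | intermediate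
4 | 2-(but-3-yn-1-yl)-1,3,3-trimethylcyclohex-1-ene | C#CCCC1=C(C)CCCC1(C)C | intermediate
5 | lithium acetylide of 4 | [Li]C#CCCC1=C(C)CCCC1(C)C | intermediate
6 | methyl 5-(2,6,6-trimethylcyclohex-1-en-1-yl)pent-2-ynoate | COC(=O)C#CCCC1=C(C)CCCC1(C)C | intermediate
7 | lithium methyl(alkenyl)cuprate, copper on the α-carbon cis to the new methyl | [Li+].COC(=O)/C([Cu-]C)=C(/C)CCC1=C(C)CCCC1(C)C | intermediate
8 | methyl (2Z)-3-methyl-5-(2,6,6-trimethylcyclohex-1-en-1-yl)pent-2-enoate | COC(=O)/C=C(/C)CCC1=C(C)CCCC1(C)C | intermediate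
9 | methyl (2Z)-3-methyl-5-(2,6,6-trimethyl-3-oxocyclohex-1-en-1-yl)pent-2-enoate | COC(=O)/C=C(/C)CCC1=C(C)C(=O)CCC1(C)C | intermediate
10 | 3-[(3Z)-5-hydroxy-3-methylpent-3-en-1-yl]-2,4,4-trimethylcyclohex-2-en-1-ol (racemic carbinol) | OC/C=C(/C)CCC1=C(C)C(O)CCC1(C)C | intermediate
11 | (2Z)-3-methyl-5-(2,6,6-trimethyl-3-oxocyclohex-1-en-1-yl)pent-2-enal | O=C/C=C(/C)CCC1=C(C)C(=O)CCC1(C)C | intermediate
12 | methyl (2S)-3-hydroxy-2-methylpropanoate | OC[C@H](C)C(=O)OC | starting material
13 | methyl (2S)-2-methyl-3-(triisopropylsilyloxy)propanoate | CC(C)[Si](C(C)C)(C(C)C)OC[C@H](C)C(=O)OC | intermediate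
14 | (2R)-2-methyl-3-(triisopropylsilyloxy)propan-1-ol | CC(C)[Si](C(C)C)(C(C)C)OC[C@H](C)CO | intermediate
15 | 5-{[(2S)-2-methyl-3-(triisopropylsilyloxy)propyl]sulfanyl}-1-phenyl-1H-tetrazole | CC(C)[Si](C(C)C)(C(C)C)OC[C@H](C)CSc1nnnn1-c1ccccc1 | intermediate
16 | corresponding sulfoxide (both configurations at sulfur) | CC(C)[Si](C(C)C)(C(C)C)OC[C@H](C)CS(=O)c1nnnn1-c1ccccc1 | intermediate
17 | 5-{[(2S)-2-methyl-3-(triisopropylsilyloxy)propyl]sulfonyl}-1-phenyl-1H-tetrazole | CC(C)[Si](C(C)C)(C(C)C)OC[C@H](C)CS(=O)(=O)c1nnnn1-c1ccccc1 | intermediate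
18 | potassium salt of 17, carbanion at C3 | [K+].CC(C)[Si](C(C)C)(C(C)C)OC[C@H](C)[CH-]S(=O)(=O)c1nnnn1-c1ccccc1 | intermediate
19 | (2R,3E,5Z)-diene, C1 as triisopropylsilyl ether | CC(C)[Si](C(C)C)(C(C)C)OC[C@H](C)/C=C/C=C(/C)CCC1=C(C)C(=O)CCC1(C)C | intermediate
20 | dioxygen | O=O | starting material
21 | (2S,3S,6R)-3,6-dihydro-1,2-dioxine, C2 branch cis to C6 methyl | CC(C)[Si](C(C)C)(C(C)C)OC[C@H](C)[C@@H]1C=C[C@@](C)(CCC2=C(C)C(=O)CCC2(C)C)OO1 | intermediate
22 | (2S,3S,6R)-1,2-dioxane silyl ether | CC(C)[Si](C(C)C)(C(C)C)OC[C@H](C)[C@@H]1CC[C@@](C)(CCC2=C(C)C(=O)CCC2(C)C)OO1 | intermediate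
23 | (2S,3S,6R)-1,2-dioxane primary alcohol | OC[C@H](C)[C@@H]1CC[C@@](C)(CCC2=C(C)C(=O)CCC2(C)C)OO1 | intermediate
24 | (2R,3S,6R)-1,2-dioxane aldehyde | O=C[C@H](C)[C@@H]1CC[C@@](C)(CCC2=C(C)C(=O)CCC2(C)C)OO1 | intermediate
25 | (2R,3S,6R)-1,2-dioxane carboxylic acid | OC(=O)[C@H](C)[C@@H]1CC[C@@](C)(CCC2=C(C)C(=O)CCC2(C)C)OO1 | intermediate
26 | methyl diacarnoate A, (2R,3S,6R) | COC(=O)[C@H](C)[C@@H]1CC[C@@](C)(CCC2=C(C)C(=O)CCC2(C)C)OO1 | target

**Total step count:** 17. **Longest linear sequence:** 13 steps (1–7, then 12–17).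

**Steps most likely to fail**

Step 13 (photooxygenation).
- What may go wrong: hydrogen abstraction (ene reaction) at C5=C6 outrunning the cycloaddition, leakage of diene geometry through a stepwise addition, or weak discrimination between the two diene faces.
- Fallback: it sets out from 14 and 11, returns at 22, and forms the two C–O bonds one at a time by known peroxide chemistry.
- C1–C5 partner: Alcohol 14 is oxidised (Swern) to (2S)-2-methyl-3-(triisopropylsilyloxy)propanal F1. Reagent-controlled allylboration, using the enantiomer of B-allyldiisopinocampheylborane that delivers the (3R)-carbinol, gives (2S,3R)-2-methyl-1-(triisopropylsilyloxy)hex-5-en-3-ol F2. MsCl/Et3N converts this into the mesylate (2S,3R)-2-methyl-1-(triisopropylsilyloxy)hex-5-en-3-yl methanesulfonate F3.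
- Ring partner and union: Enal 11 is decarbonylated with RhCl(PPh3)3 in hot toluene to 2,4,4-trimethyl-3-(3-methylbut-3-en-1-yl)cyclohex-2-en-1-one F4. Cross-metathesis of F3 with F4 (second-generation Hoveyda–Grubbs catalyst) gives the trisubstituted C5=C6 alkene mesylate F5, whose geometry is irrelevant.
- Peroxide: Mukaiyama–Isayama peroxidation (Co(thd)2, O2, Et3SiH) places a triethylsilylperoxy group on the tertiary carbon C6 and gives the silyl peroxide mesylate F6 as both C6 epimers. Buffered fluoride (Bu4NF/AcOH, 0 °C) frees the hydroperoxide mesylate F7. Cs2CO3 in DMF closes the dioxane by 6-exo-tet SN2 displacement of the mesylate with inversion at C3.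
- Outcome: this should give 22 together with the (2S,3S,6S)-dioxane C6 epimer F8, which is removed by chromatography. C2 still comes from the hydroxy ester, C3 is set by the reagent, only C6 is left to separation, and step 14 is no longer needed.

Step 5 (allylic oxidation).
- What may go wrong: oxidation at the side-chain methylene C8 or at the ring methyl group instead of the ring CH2, or over-oxidation.
- Fallback: it sets out from 1, returns at 9, and installs the ring carbonyl while C7 and C8 are still vinylic. The side chain is then rebuilt by cross-coupling.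
- Ring fragment: β-Ionone 1 is oxidised (CrO3, 3,5-dimethylpyrazole) to 4-oxo-β-ionone F9. Hydrogenation (H2, Pd/C) of the disubstituted alkene gives 4-oxo-7,8-dihydro-β-ionone F10. Baeyer–Villiger oxidation of the methyl ketone (CF3CO3H, Na2HPO4), in which the primary alkyl group migrates in preference to methyl, gives 2-(2,6,6-trimethyl-3-oxocyclohex-1-en-1-yl)ethyl acetate F11. Methanolysis (K2CO3, MeOH) gives 3-(2-hydroxyethyl)-2,4,4-trimethylcyclohex-2-en-1-one F12, and I2/PPh3/imidazole gives 3-(2-iodoethyl)-2,4,4-trimethylcyclohex-2-en-1-one F13.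
- Coupling: Zinc insertion (activated Zn, THF), which tolerates the ketone, gives the alkylzinc iodide F14. Negishi coupling (Pd(PPh3)4) with methyl (Z)-3-iodobut-2-enoate F15 (from methyl but-2-ynoate, NaI and AcOH) proceeds with retention at the iodo-alkene and gives 9 with the chain cis to the ester.

Step 12 (fragment union).
- What may go wrong: base-induced isomerisation of the (Z)-enal through its dienolate, enolisation of the ring ketone, or poor E/Z selectivity at C3=C4.
- Fallback: it sets out from 14 and 11, returns at 19, and joins the fragments without base by olefin cross-metathesis.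
- Sequence: The aldehyde F1, made from 14 as described above, is methylenated (Ph3P=CH2) to triisopropyl{[(2R)-2-methylbut-3-en-1-yl]oxy}silane F16. Enal 11 is methylenated only at the aldehyde with CH2I2/Zn/Ti(OiPr)4 to 2,4,4-trimethyl-3-[(3Z)-3-methylhexa-3,5-dien-1-yl]cyclohex-2-en-1-one F17.
- Outcome: the second-generation Hoveyda–Grubbs catalyst engages only the two monosubstituted vinyl ends, because the trisubstituted C5=C6 bond and the enone alkene are too hindered. It should form the (E)-C3=C4 bond of 19 under thermodynamic control.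

**Further compounds**
F1 | step 13 | (2S)-2-methyl-3-(triisopropylsilyloxy)propanal | CC(C)[Si](C(C)C)(C(C)C)OC[C@H](C)C=O
F2 | step 13 | (2S,3R)-2-methyl-1-(triisopropylsilyloxy)hex-5-en-3-ol | CC(C)[Si](C(C)C)(C(C)C)OC[C@H](C)[C@H](O)CC=C
F3 | step 13 | (2S,3R)-2-methyl-1-(triisopropylsilyloxy)hex-5-en-3-yl methanesulfonate | CC(C)[Si](C(C)C)(C(C)C)OC[C@H](C)[C@H](OS(C)(=O)=O)CC=C
F4 | step 13 | 2,4,4-trimethyl-3-(3-methylbut-3-en-1-yl)cyclohex-2-en-1-one | C=C(C)CCC1=C(C)C(=O)CCC1(C)C
F5 | step 13 | (2S,3R)-2,6-dimethyl-8-(2,6,6-trimethyl-3-oxocyclohex-1-en-1-yl)-1-(triisopropylsilyloxy)oct-5-en-3-yl methanesulfonate (E/Z mixture) | CC(C)[Si](C(C)C)(C(C)C)OC[C@H](C)[C@H](OS(C)(=O)=O)CC=C(C)CCC1=C(C)C(=O)CCC1(C)C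
F6 | step 13 | C6 triethylsilylperoxy derivative of saturated F5 (both C6 epimers) | CC(C)[Si](C(C)C)(C(C)C)OC[C@H](C)[C@H](OS(C)(=O)=O)CCC(C)(CCC1=C(C)C(=O)CCC1(C)C)OO[Si](CC)(CC)CC
F7 | step 13 | C6 hydroperoxide mesylate (both C6 epimers) | CC(C)[Si](C(C)C)(C(C)C)OC[C@H](C)[C@H](OS(C)(=O)=O)CCC(C)(CCC1=C(C)C(=O)CCC1(C)C)OO
F8 | step 13 | (2S,3S,6S)-1,2-dioxane silyl ether, C6 epimer of 22 | CC(C)[Si](C(C)C)(C(C)C)OC[C@H](C)[C@@H]1CC[C@](C)(CCC2=C(C)C(=O)CCC2(C)C)OO1
F9 | step 5 | 4-oxo-β-ionone, 2,4,4-trimethyl-3-[(1E)-3-oxobut-1-en-1-yl]cyclohex-2-en-1-one | CC(=O)/C=C/C1=C(C)C(=O)CCC1(C)C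
F10 | step 5 | 4-oxo-7,8-dihydro-β-ionone, 2,4,4-trimethyl-3-(3-oxobutyl)cyclohex-2-en-1-one | CC(=O)CCC1=C(C)C(=O)CCC1(C)C
F11 | step 5 | 2-(2,6,6-trimethyl-3-oxocyclohex-1-en-1-yl)ethyl acetate | CC(=O)OCCC1=C(C)C(=O)CCC1(C)C
F12 | step 5 | 3-(2-hydroxyethyl)-2,4,4-trimethylcyclohex-2-en-1-one | OCCC1=C(C)C(=O)CCC1(C)C
F13 | step 5 | 3-(2-iodoethyl)-2,4,4-trimethylcyclohex-2-en-1-one | ICCC1=C(C)C(=O)CCC1(C)C
F14 | step 5 | [2-(2,6,6-trimethyl-3-oxocyclohex-1-en-1-yl)ethyl]zinc iodide | I[Zn]CCC1=C(C)C(=O)CCC1(C)C
F15 | step 5 | methyl (Z)-3-iodobut-2-enoate | COC(=O)/C=C(/C)I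
F16 | step 12 | triisopropyl{[(2R)-2-methylbut-3-en-1-yl]oxy}silane | CC(C)[Si](C(C)C)(C(C)C)OC[C@H](C)C=C
F17 | step 12 | 2,4,4-trimethyl-3-[(3Z)-3-methylhexa-3,5-dien-1-yl]cyclohex-2-en-1-one | C=C/C=C(/C)CCC1=C(C)C(=O)CCC1(C)C
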